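The route rests on cutting the C8=C9 trisubstituted olefin of the cycloheptene (ring atoms C1, C5, C6, C7, C8, C9, C10), the bond of that ring most remote from the stereocentres. Ring-closing olefin metathesis of a fully substituted cyclopentane that carries an allyl group on C1 and a 1-(aroyloxy)-3-methylbut-3-enyl arm on C5 closes the seven-membered ring onto the existing five-membered ring in one operation; the rigid trans-fused bicycle then dictates the C2 carbinol configuration. The precursor is built from (S)-4-silyloxycyclopentenone by two anti conjugate additions, an aldol addition and an isopropyl addition, the silyloxy group serving as a stereochemical relay.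

Key step: step 6

Remark on numbering: daucane locants are used for the bicycles and, in the Why lines, for the monocyclic precursors. C1 is the methyl-bearing ring-fusion carbon, C2 (CH–O) and C3 (CH2) complete the cyclopentane, C4 is the isopropyl carbinol carbon, C5 the ring-fusion CH, C6 the carbon bearing the 4-methoxybenzoate, then C7 (CH2), C8 (methyl-bearing olefinic carbon), C9 (olefinic CH) and C10 (CH2 bonded to C1). β is the face of the C1 methyl group.

Step 1
Reactants: 1 (4S)-4-[(tert-butyldimethylsilyl)oxy]cyclopent-2-en-1-one; 2 allylmagnesium bromide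
Product: 4 (4S)-4-[(tert-butyldimethylsilyl)oxy]-3-(prop-2-en-1-yl)cyclopent-2-en-1-one, via trimethylsilyl enol ether 3 (not isolated)
Conditions: allylMgBr, CuBr·SMe2 (1.3 equiv), Me3SiCl, THF, −78 °C; crude 3, then Pd(OAc)2 (1.1 equiv), MeCN, rt
Reagents that add atoms: allylmagnesium bromide (2), C=CC[Mg]Br; chlorotrimethylsilane, C[Si](C)(C)Cl (its silyl group is carried only by intermediate 3)
Why: Copper-mediated conjugate addition of the allyl group occurs anti to the silyloxy group and silyl trapping fixes the enolate regiochemistry, so that Saegusa–Ito oxidation of 3 can restore the enone only toward the allyl-bearing carbon; the transient stereocentre is erased and the (S) silyloxy centre of 1 is untouched.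

Step 2
Reactants: 5 3-methylbut-3-en-1-ol
Product: 6 3-methylbut-3-enal
Conditions: Dess–Martin periodinane, CH2Cl2, 0 °C; cold aqueous wash, solution used at once
Reagents that add atoms: none
Why: Dess–Martin oxidation of a primary alcohol under non-basic conditions should give the β,γ-unsaturated aldehyde without isomerisation into conjugation.

Step 3
Reactants: 4 (4S)-4-[(tert-butyldimethylsilyl)oxy]-3-(prop-2-en-1-yl)cyclopent-2-en-1-one; 7 methylmagnesium bromide; 6 3-methylbut-3-enal
Product: 9 (2S,3R,4S)-4-[(tert-butyldimethylsilyl)oxy]-2-[(1S)-1-hydroxy-3-methylbut-3-en-1-yl]-3-methyl-3-(prop-2-en-1-yl)cyclopentan-1-one, via bromomagnesium enolate 8 (not isolated)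
Conditions: MeMgBr (1.2 equiv), CuBr·SMe2 (10 mol %), THF, −40 °C; then 6, −78 °C; aq. NH4Cl
Reagents that add atoms: methylmagnesium bromide (7), C[Mg]Br; 3-methylbut-3-enal (6), CC(=C)CC=O
Why: Copper-catalysed (Kharasch-type) conjugate addition of the methyl group anti to the adjacent silyloxy group sets the quaternary C1 (R; methyl trans to OTBS, allyl cis), and the (E)-configured ring enolate 8 then adds to 6 through a chair Zimmerman–Traxler transition state on the β face, anti to both the allyl and the silyloxy group, which should give the anti aldol with C5 (S) and C6 (S).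

Step 4
Reactants: 9 (2S,3R,4S)-4-[(tert-butyldimethylsilyl)oxy]-2-[(1S)-1-hydroxy-3-methylbut-3-en-1-yl]-3-methyl-3-(prop-2-en-1-yl)cyclopentan-1-one; 10 isopropylmagnesium chloride
Product: 11 (1R,2S,3R,4S)-4-[(tert-butyldimethylsilyl)oxy]-2-[(1S)-1-hydroxy-3-methylbut-3-en-1-yl]-3-methyl-1-(propan-2-yl)-3-(prop-2-en-1-yl)cyclopentan-1-ol
Conditions: i-PrMgCl (4 equiv), anhydrous CeCl3 (4 equiv), THF, −78 → 0 °C
Reagents that add atoms: isopropylmagnesium chloride (10), CC(C)[Mg]Cl
Why: CeCl3-promoted Grignard 1,2-addition (organocerium-type, which suppresses enolisation, β-elimination of the silyloxy group, retro-aldol cleavage and β-hydride reduction) should attack the C4 ketone anti to the chelated C5 side chain, placing isopropyl α and the new tertiary hydroxyl β (C4 R, cis to the C1 methyl).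

Step 5
Reactants: 11 the diol of step 4; 12 4-methoxybenzoyl chloride
Product: 13 (1S)-1-[(1S,2R,3S,5R)-3-[(tert-butyldimethylsilyl)oxy]-5-hydroxy-2-methyl-5-(propan-2-yl)-2-(prop-2-en-1-yl)cyclopentyl]-3-methylbut-3-en-1-yl 4-methoxybenzoate
Conditions: 4-MeOC6H4COCl, Et3N, DMAP (cat.), CH2Cl2, 0 °C → rt
Reagents that add atoms: 4-methoxybenzoyl chloride (12), COc1ccc(cc1)C(Cl)=O
Why: DMAP-catalysed acylation (nucleophilic catalysis) should take the secondary C6 hydroxyl and leave the tertiary C4 hydroxyl, with O2 still silylated and no stereocentre touched.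

Step 6
Reactants: 13 the triene 4-methoxybenzoate of step 5
Product: 14 (1R,2S,4R,5S,6S)-2-[(tert-butyldimethylsilyl)oxy]-4-hydroxydauc-8-en-6-yl 4-methoxybenzoate (trans-fused; 2α-silyloxy)
Conditions: second-generation Grubbs catalyst RuCl2(=CHPh)(PCy3)(H2IMes) (5 mol %), CH2Cl2 (2 mM), 40 °C
Reagents that add atoms: none
Why: The ruthenium benzylidene should load onto the unhindered monosubstituted allyl olefin on C1 to give an alkylidene at C9, which adds to the 1,1-disubstituted C8=CH2 olefin by [2+2] cycloaddition to a ruthenacyclobutane and cycloreverts with loss of ethylene (Chauvin mechanism). The closest known reaction type is ring-closing olefin metathesis to trisubstituted cycloheptenes. The cycloheptene is closed in the seven-membered, endocyclic-olefin mode by forming C8=C9, whose Z geometry is dictated by the ring, while the cyclopentane is a spectator. No stereocentre is created or touched; the trans ring fusion is inherited from the allyl arm on C1 (α) and the carbinol arm on C5 (β) set in step 3. The step needs cyclisation to win over intermolecular cross-metathesis, which high dilution, the single initiation site, the gearing of the two arms by the fully substituted C1 and C4 and the irreversible loss of ethylene should secure; no other olefin pair can form an unstrained ring.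

Step 7
Reactants: 14 the bicyclic silyl ether of step 6
Product: 15 (1R,2S,4R,5S,6S)-2,4-dihydroxydauc-8-en-6-yl 4-methoxybenzoate (2α-alcohol)
Conditions: HF·pyridine, pyridine/THF, 0 °C → rt
Reagents that add atoms: none
Why: Fluoride-driven Si–O cleavage under buffered, non-basic conditions should free the C2 hydroxyl without the acyl migration or ester cleavage that a basic fluoride source could cause.

Step 8
Reactants: 15 the 2α-alcohol of step 7
Product: 16 (1R,4R,5S,6S)-4-hydroxy-2-oxodauc-8-en-6-yl 4-methoxybenzoate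
Conditions: Dess–Martin periodinane, CH2Cl2, 0 °C → rt
Reagents that add atoms: none
Why: Dess–Martin oxidation should convert the only secondary alcohol into the C2 ketone under non-basic conditions that spare the tertiary β-hydroxyl (no retro-aldol or dehydration), deliberately erasing the C2 centre that served as the relay.

Step 9
Reactants: 16 the C2 ketone of step 8
Product: 17 (1R,2R,4R,5S,6S)-2,4-dihydroxydauc-8-en-6-yl 4-methoxybenzoate (2β-alcohol)
Conditions: NaBH4, MeOH, −20 °C
Reagents that add atoms: none
Why: In this borohydride reduction of a cyclopentanone next to a quaternary carbon in a trans-fused bicycle (the 17-oxo steroid situation), hydride should attack the α face, opposite the pseudo-axial C1 methyl and the β C4 hydroxyl, giving the 2β alcohol (C2 R, cis to the methyl) while the aryl ester is inert.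

Step 10
Reactants: 17 the 2β-alcohol of step 9; 18 angelic acid, (Z)-2-methylbut-2-enoic acid
Product: 20 (1R,2R,4R,5S,6S)-4-hydroxy-2-{[(Z)-2-methylbut-2-enoyl]oxy}dauc-8-en-6-yl 4-methoxybenzoate (CNP0204191.1), via mixed anhydride 19 (not isolated)
Conditions: 18, 2,4,6-trichlorobenzoyl chloride, Et3N, toluene, rt; then 17, 80 °C
Reagents that add atoms: angelic acid (18), C/C=C(/C)C(O)=O; 2,4,6-trichlorobenzoyl chloride, O=C(Cl)c1c(Cl)cc(Cl)cc1Cl (its atoms stay only in intermediate 19)
Why: Yamaguchi esterification through mixed anhydride 19, run without DMAP to avoid the addition–elimination that isomerises the Z acyl unit to the E isomer, should acylate the secondary 2β hydroxyl selectively over the tertiary C4 hydroxyl with retention at C2.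

Compound list
1 | (4S)-4-[(tert-butyldimethylsilyl)oxy]cyclopent-2-en-1-one | CC(C)(C)[Si](C)(C)O[C@H]1CC(=O)C=C1 | starting material
2 | allylmagnesium bromide | C=CC[Mg]Br | starting material
3 | (3S,4S)-4-[(tert-butyldimethylsilyl)oxy]-3-(prop-2-en-1-yl)-1-[(trimethylsilyl)oxy]cyclopent-1-ene (allyl trans to OTBS) | CC(C)(C)[Si](C)(C)O[C@H]1CC(O[Si](C)(C)C)=C[C@@H]1CC=C | intermediate
4 | (4S)-4-[(tert-butyldimethylsilyl)oxy]-3-(prop-2-en-1-yl)cyclopent-2-en-1-one | CC(C)(C)[Si](C)(C)O[C@H]1CC(=O)C=C1CC=C | intermediate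
5 | 3-methylbut-3-en-1-ol | CC(=C)CCO | starting material
6 | 3-methylbut-3-enal | CC(=C)CC=O | intermediate
7 | methylmagnesium bromide | C[Mg]Br | starting material
8 | bromomagnesium (3R,4S)-4-[(tert-butyldimethylsilyl)oxy]-3-methyl-3-(prop-2-en-1-yl)cyclopent-1-en-1-olate | CC(C)(C)[Si](C)(C)O[C@H]1CC(O[Mg]Br)=C[C@@]1(C)CC=C | intermediate
9 | (2S,3R,4S)-4-[(tert-butyldimethylsilyl)oxy]-2-[(1S)-1-hydroxy-3-methylbut-3-en-1-yl]-3-methyl-3-(prop-2-en-1-yl)cyclopentan-1-one | CC(C)(C)[Si](C)(C)O[C@H]1CC(=O)[C@H]([C@@H](O)CC(C)=C)[C@@]1(C)CC=C | intermediate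
10 | isopropylmagnesium chloride | CC(C)[Mg]Cl | starting material
11 | (1R,2S,3R,4S)-4-[(tert-butyldimethylsilyl)oxy]-2-[(1S)-1-hydroxy-3-methylbut-3-en-1-yl]-3-methyl-1-(propan-2-yl)-3-(prop-2-en-1-yl)cyclopentan-1-ol | CC(C)(C)[Si](C)(C)O[C@H]1C[C@@](O)(C(C)C)[C@H]([C@@H](O)CC(C)=C)[C@@]1(C)CC=C | intermediate
12 | 4-methoxybenzoyl chloride | COc1ccc(cc1)C(Cl)=O | starting material
13 | (1S)-1-[(1S,2R,3S,5R)-3-[(tert-butyldimethylsilyl)oxy]-5-hydroxy-2-methyl-5-(propan-2-yl)-2-(prop-2-en-1-yl)cyclopentyl]-3-methylbut-3-en-1-yl 4-methoxybenzoate | CC(C)(C)[Si](C)(C)O[C@H]1C[C@@](O)(C(C)C)[C@H]([C@@H](OC(=O)c2ccc(OC)cc2)CC(C)=C)[C@@]1(C)CC=C | intermediate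
14 | (1R,2S,4R,5S,6S)-2-[(tert-butyldimethylsilyl)oxy]-4-hydroxydauc-8-en-6-yl 4-methoxybenzoate | CC(C)(C)[Si](C)(C)O[C@H]1C[C@@](O)(C(C)C)[C@@H]2[C@@H](OC(=O)c3ccc(OC)cc3)CC(C)=CC[C@]21C | intermediate
15 | (1R,2S,4R,5S,6S)-2,4-dihydroxydauc-8-en-6-yl 4-methoxybenzoate (2α-alcohol) | O[C@H]1C[C@@](O)(C(C)C)[C@@H]2[C@@H](OC(=O)c3ccc(OC)cc3)CC(C)=CC[C@]21C | intermediate
16 | (1R,4R,5S,6S)-4-hydroxy-2-oxodauc-8-en-6-yl 4-methoxybenzoate | O=C1C[C@@](O)(C(C)C)[C@@H]2[C@@H](OC(=O)c3ccc(OC)cc3)CC(C)=CC[C@]21C | intermediate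
17 | (1R,2R,4R,5S,6S)-2,4-dihydroxydauc-8-en-6-yl 4-methoxybenzoate (2β-alcohol) | O[C@@H]1C[C@@](O)(C(C)C)[C@@H]2[C@@H](OC(=O)c3ccc(OC)cc3)CC(C)=CC[C@]21C | intermediate
18 | angelic acid, (Z)-2-methylbut-2-enoic acid | C/C=C(/C)C(O)=O | starting material
19 | (Z)-2-methylbut-2-enoic 2,4,6-trichlorobenzoic anhydride | C/C=C(/C)C(=O)OC(=O)c1c(Cl)cc(Cl)cc1Cl | intermediate
20 | (1R,2R,4R,5S,6S)-4-hydroxy-2-{[(Z)-2-methylbut-2-enoyl]oxy}dauc-8-en-6-yl 4-methoxybenzoate (CNP0204191.1) | C/C=C(/C)C(=O)O[C@@H]1C[C@@](O)(C(C)C)[C@@H]2[C@@H](OC(=O)c3ccc(OC)cc3)CC(C)=CC[C@]21C | target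

Total step count: 10.
Longest linear sequence: 9 steps (1 → 4 → 9 → 11 → 13 → 14 → 15 → 16 → 17 → 20; step 2 is a one-step side branch).

Steps most likely to fail

Step 3. The anti versus syn selection at C6 may erode in the aldol addition, through open transition states or partial proton transfer from the enolisable aldehyde.

Step 4. Enolisation, β-elimination of the silyloxy group, retro-aldol cleavage or β-hydride reduction may outrun addition to the hindered ketone, and facial control may be lost in the flexible monocycle. The fallback moves ring closure ahead of the isopropyl addition. It sets out from 9, which is silylated (TESOTf, 2,6-lutidine) to the triethylsilyl ether F1. Ring-closing metathesis under the conditions of step 6 gives the trans-fused bicyclic ketone F2. Addition of i-PrMgCl/CeCl3 to this rigid ketone from the α face gives the tertiary alcohol F3. Selective removal of the triethylsilyl group (PPTS, MeOH) gives the bicyclic diol F4. Acylation as in step 5 returns to the route at 14.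

Step 10. The activated Z acyl unit may isomerise to the E isomer, or acylation of the neopentyl-type alcohol may stall. The fallback builds the Z olefin on the ester instead. It sets out from 17, which is esterified with 2-[bis(2,2,2-trifluoroethoxy)phosphoryl]propanoic acid (DCC, DMAP) to the phosphonate ester F5 (either epimer at the phosphonate carbon). Still–Gennari olefination with acetaldehyde (KHMDS, 18-crown-6, THF, −78 °C) should give the Z olefin under kinetic control. The route is rejoined at 20.

Further compounds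
F1 | step 4 | triethylsilyl ether of 9 at O6 | CC(C)(C)[Si](C)(C)O[C@H]1CC(=O)[C@H]([C@@H](O[Si](CC)(CC)CC)CC(C)=C)[C@@]1(C)CC=C
F2 | step 4 | trans-fused bicyclic ketone, (1R,2S,5S,6S)-2-[(tert-butyldimethylsilyl)oxy]-6-[(triethylsilyl)oxy]-4-oxo-8-methylbicyclo[5.3.0]dec-8-ene skeleton in daucane numbering without the isopropyl group | CC(C)(C)[Si](C)(C)O[C@H]1CC(=O)[C@@H]2[C@@H](O[Si](CC)(CC)CC)CC(C)=CC[C@]21C
F3 | step 4 | (1R,2S,4R,5S,6S)-2-[(tert-butyldimethylsilyl)oxy]-6-[(triethylsilyl)oxy]dauc-8-en-4-ol | CC(C)(C)[Si](C)(C)O[C@H]1C[C@@](O)(C(C)C)[C@@H]2[C@@H](O[Si](CC)(CC)CC)CC(C)=CC[C@]21C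
F4 | step 4 | (1R,2S,4R,5S,6S)-2-[(tert-butyldimethylsilyl)oxy]dauc-8-ene-4,6-diol | CC(C)(C)[Si](C)(C)O[C@H]1C[C@@](O)(C(C)C)[C@@H]2[C@@H](O)CC(C)=CC[C@]21C
F5 | step 10 | 2-[bis(2,2,2-trifluoroethoxy)phosphoryl]propanoate of 17 at O2 (epimeric at the phosphonate carbon) | CC(C(=O)O[C@@H]1C[C@@](O)(C(C)C)[C@@H]2[C@@H](OC(=O)c3ccc(OC)cc3)CC(C)=CC[C@]21C)P(=O)(OCC(F)(F)F)OCC(F)(F)F
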